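**Retrosynthetic overview**

- Target 19 is a 2,5-disubstituted 1H-pyrrole: N1–H, C2 carries the formyl group, C5 carries the n-C19 chain, and C3 and C4 are both plain CH. This unsubstituted C3–C4 edge, flanked by the two substituted carbons, is the feature the route rests on.
- The C3=C4 bond is cut back to two vinyl groups on a secondary amine (diene amino ester 13). The only ring is closed by olefin metathesis as 3-pyrroline 16 (step 7) and then dehydrogenated to the pyrrole (step 8).
- The formyl group travels as a methyl ester and is released at the end through the Weinreb amide and hydride.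
- Diene 13 comes from a Petasis three-component coupling of docos-1-en-3-amine 8, glyoxylic acid and a vinylboronate, then esterification.
- Amine 8 comes from icosan-1-ol by oxidation, N-sulfinyl imine formation, vinyl Grignard addition and N–S cleavage.

Key step: step 7

Remark on the chemistry: both sp3 stereocentres of 13 and 16 vanish on aromatisation, so racemic tert-butanesulfinamide is assumed and diastereomer mixtures are carried on unseparated. Their SMILES are therefore written without descriptors.

**Route**

Step 1
Reactants: 1 icosan-1-ol
Product: 2 icosanal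
Conditions: TEMPO (10 mol %), PhI(OAc)2 (1.1 equiv), CH2Cl2, rt
Reagents that add atoms: none
Why: Oxoammonium (TEMPO-catalysed) oxidation of a primary alcohol should stop at the aldehyde because no water is present to form the hydrate needed for over-oxidation.

Step 2
Reactants: 2 icosanal; 3 2-methylpropane-2-sulfinamide (racemic)
Product: 4 (E)-N-icosylidene-2-methylpropane-2-sulfinamide (racemic at sulfur)
Conditions: CuSO4 (anhydrous, 2 equiv), CH2Cl2, rt
Reagents that add atoms: none
Why: Condensation of an aldehyde with tert-butanesulfinamide, driven by the Lewis acidic dehydrating agent, should give the E-configured N-sulfinyl aldimine without enolisation of the aliphatic aldehyde.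

Step 3
Reactants: 4 (E)-N-icosylidene-2-methylpropane-2-sulfinamide; 5 vinylmagnesium bromide
Product: 6 N-(docos-1-en-3-yl)-2-methylpropane-2-sulfinamide (racemic, one relative configuration expected to predominate)
Conditions: CH2=CHMgBr (1 M in THF, 2 equiv), CH2Cl2, −78 to −40 °C; then H2O
Reagents that add atoms: none
Why: 1,2-Addition of a Grignard reagent to an N-tert-butanesulfinyl aldimine is reliable because the sulfinyl group activates the C=N bond and blocks over-addition; the new carbinamine centre is set relative to sulfur through a chair-like magnesium chelate, though its configuration is of no consequence here.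

Step 4
Reactants: 6 N-(docos-1-en-3-yl)-2-methylpropane-2-sulfinamide
Product: 8 docos-1-en-3-amine (racemic), via docos-1-en-3-aminium chloride 7 (not isolated)
Conditions: HCl (4 M in dioxane, 2 equiv), MeOH, 0 °C to rt; then aq. NaOH, Et2O extraction
Reagents that add atoms: none
Why: Acidic methanolysis of the S–N bond is the standard sulfinamide cleavage, the terminal alkene is inert to HCl at this temperature, and the basic work-up should liberate the free allylic amine.

Step 5
Reactants: 8 docos-1-en-3-amine; 9 glyoxylic acid monohydrate; 10 vinylboronic acid pinacol ester (4,4,5,5-tetramethyl-2-vinyl-1,3,2-dioxaborolane)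
Product: 12 2-(docos-1-en-3-ylamino)but-3-enoic acid (racemic mixture of both diastereomers), via 2-(docos-1-en-3-ylimino)acetic acid 11 (not isolated)
Conditions: CH2Cl2/1,1,1,3,3,3-hexafluoropropan-2-ol (9:1), rt to 40 °C
Reagents that add atoms: none
Why: Petasis borono-Mannich reaction: amine and glyoxylic acid condense to imino acid 11, whose carboxylate binds boron and delivers the vinyl group intramolecularly to the iminium carbon; the new α-centre forms without useful control, which is acceptable because step 8 destroys it.

Step 6
Reactants: 12 2-(docos-1-en-3-ylamino)but-3-enoic acid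
Product: 13 methyl 2-(docos-1-en-3-ylamino)but-3-enoate (racemic mixture of both diastereomers)
Conditions: TMSCHN2 (2 M in hexanes), toluene/MeOH (4:1), 0 °C to rt
Reagents that add atoms: trimethylsilyldiazomethane, C[Si](C)(C)C=[N+]=[N-]
Why: Methyl ester formation with trimethylsilyldiazomethane in methanol is a neutral O-alkylation of the carboxylate, so the secondary amine and the isomerisation-prone β,γ-unsaturated α-amino acid unit should remain untouched.

Step 7
Reactants: 13 methyl 2-(docos-1-en-3-ylamino)but-3-enoate
Product: 16 methyl 5-nonadecyl-2,5-dihydro-1H-pyrrole-2-carboxylate (racemic cis/trans mixture), via diene ammonium tosylate 14 (not isolated), via pyrrolinium tosylate 15 (not isolated)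
Conditions: TsOH·H2O (1.05 equiv), CH2Cl2 (0.01 M), rt; then second-generation Hoveyda–Grubbs catalyst RuCl2(H2IMes)(=CH-C6H4-2-OiPr) (5 mol %), 1,4-benzoquinone (10 mol %), 40 °C; then aq. NaHCO3
Reagents that add atoms: none
Why: The ruthenium benzylidene initiates on one terminal vinyl group of ammonium salt 14 by [2+2] cycloaddition and cycloreversion, and the resulting alkylidene is captured by the second vinyl group through a ruthenacyclobutane whose collapse expels ethene and forms the C3=C4 bond. The closest known reaction type is ring-closing metathesis of diallylamine salts and N-acyl diallylamines to 3-pyrrolines. The single ring closes as an unstrained five-membered ring by joining the two inner alkene carbons of a 1,6-diene, which necessarily gives the cis ring alkene. No stereocentre is created; C2 and C5 are carried through as a cis/trans mixture that converges in step 8. The selectivity required is ring closure over coordination of nitrogen to ruthenium, over ruthenium-hydride migration of the vinylglycine double bond into conjugation with the ester, and over intermolecular metathesis; full N-protonation by TsOH, the quinone hydride scavenger, high dilution and the intrinsically fast five-ring closure of two monosubstituted alkenes should secure it.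

Step 8
Reactants: 16 methyl 5-nonadecyl-2,5-dihydro-1H-pyrrole-2-carboxylate
Product: 17 methyl 5-nonadecyl-1H-pyrrole-2-carboxylate
Conditions: DDQ (1.05 equiv), CH2Cl2, 0 °C to rt
Reagents that add atoms: none
Why: Oxidative aromatisation of a 3-pyrroline by a high-potential quinone: hydride abstraction from the doubly activated (allylic, α-amino) C5–H or C2–H, then proton loss and tautomerisation, should give the aromatic pyrrole and erase both stereocentres.

Step 9
Reactants: 17 methyl 5-nonadecyl-1H-pyrrole-2-carboxylate
Product: 18 N-methoxy-N-methyl-5-nonadecyl-1H-pyrrole-2-carboxamide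
Conditions: MeNH(OMe)·HCl (3 equiv), AlMe3 (2 M in toluene, 3 equiv), toluene, 0 to 80 °C; then cold aq. HCl (1 M)
Reagents that add atoms: N,O-dimethylhydroxylamine hydrochloride, CNOC.Cl
Why: Weinreb aminolysis of an ester with the dimethylaluminium amide made from AlMe3 and the amine hydrochloride; the pyrrole N–H is metalated first, hence the excess reagent, and the Lewis acidic aluminium should keep the ester carbonyl activated.

Step 10
Reactants: 18 N-methoxy-N-methyl-5-nonadecyl-1H-pyrrole-2-carboxamide
Product: 19 5-nonadecyl-1H-pyrrole-2-carbaldehyde
Conditions: LiAlH4 (1.5 equiv), THF, −20 to 0 °C; then H2O, aq. NaOH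
Reagents that add atoms: none
Why: Weinreb amide reduction: after deprotonation of the pyrrole N–H one hydride adds to the amide, and chelation by the N-methoxy group holds the tetrahedral stage until aqueous work-up, which should release the aldehyde without over-reduction.

**Compound list**

1 | icosan-1-ol | CCCCCCCCCCCCCCCCCCCCO | starting material
2 | icosanal | CCCCCCCCCCCCCCCCCCCC=O | intermediate
3 | 2-methylpropane-2-sulfinamide (racemic) | CC(C)(C)S(N)=O | starting material
4 | (E)-N-icosylidene-2-methylpropane-2-sulfinamide (racemic at sulfur) | CCCCCCCCCCCCCCCCCCC/C=N/S(=O)C(C)(C)C | intermediate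
5 | vinylmagnesium bromide | C=C[Mg]Br | starting material
6 | N-(docos-1-en-3-yl)-2-methylpropane-2-sulfinamide (racemic) | C=CC(NS(=O)C(C)(C)C)CCCCCCCCCCCCCCCCCCC | intermediate
7 | docos-1-en-3-aminium chloride (racemic) | C=CC([NH3+])CCCCCCCCCCCCCCCCCCC.[Cl-] | intermediate (not isolated)
8 | docos-1-en-3-amine (racemic) | C=CC(N)CCCCCCCCCCCCCCCCCCC | intermediate
9 | glyoxylic acid monohydrate | O=CC(=O)O.O | starting material
10 | vinylboronic acid pinacol ester | C=CB1OC(C)(C)C(C)(C)O1 | starting material
11 | 2-(docos-1-en-3-ylimino)acetic acid (racemic) | C=CC(N=CC(=O)O)CCCCCCCCCCCCCCCCCCC | intermediate (not isolated)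
12 | 2-(docos-1-en-3-ylamino)but-3-enoic acid (racemic, both diastereomers) | C=CC(NC(C=C)C(=O)O)CCCCCCCCCCCCCCCCCCC | intermediate
13 | methyl 2-(docos-1-en-3-ylamino)but-3-enoate (racemic, both diastereomers) | C=CC(NC(C=C)C(=O)OC)CCCCCCCCCCCCCCCCCCC | intermediate
14 | (docos-1-en-3-yl)(1-methoxy-1-oxobut-3-en-2-yl)ammonium 4-methylbenzenesulfonate | C=CC([NH2+]C(C=C)C(=O)OC)CCCCCCCCCCCCCCCCCCC.Cc1ccc(S(=O)(=O)[O-])cc1 | intermediate (not isolated)
15 | 2-(methoxycarbonyl)-5-nonadecyl-2,5-dihydro-1H-pyrrol-1-ium 4-methylbenzenesulfonate (cis/trans mixture) | CCCCCCCCCCCCCCCCCCCC1C=CC(C(=O)OC)[NH2+]1.Cc1ccc(S(=O)(=O)[O-])cc1 | intermediate (not isolated)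
16 | methyl 5-nonadecyl-2,5-dihydro-1H-pyrrole-2-carboxylate (racemic, cis/trans mixture) | CCCCCCCCCCCCCCCCCCCC1C=CC(C(=O)OC)N1 | intermediate
17 | methyl 5-nonadecyl-1H-pyrrole-2-carboxylate | CCCCCCCCCCCCCCCCCCCc1ccc(C(=O)OC)[nH]1 | intermediate
18 | N-methoxy-N-methyl-5-nonadecyl-1H-pyrrole-2-carboxamide | CCCCCCCCCCCCCCCCCCCc1ccc(C(=O)N(C)OC)[nH]1 | intermediate
19 | 5-nonadecyl-1H-pyrrole-2-carbaldehyde | CCCCCCCCCCCCCCCCCCCc1ccc(C=O)[nH]1 | target

**Step count**

Total steps: 10. Longest linear sequence: 10 (from icosan-1-ol 1).

**Steps most likely to fail**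

1. Step 7 (ring-closing metathesis). The catalyst may be arrested by incompletely protonated amine. The vinylglycine double bond may migrate into conjugation with the ester before ring closure, and the diene may oligomerise intermolecularly. The fallback gives up metathesis and builds the pyrrole by condensation; it sets out from icosanal 2 and comes back at the target 19. The Grignard reagent from 2-(2-bromoethyl)-1,3-dioxolane and Mg (THF, below 30 °C) would be added to 2 to give 1-(1,3-dioxolan-2-yl)docosan-3-ol F1. Oxidation with Dess–Martin periodinane (NaHCO3, CH2Cl2) should give 1-(1,3-dioxolan-2-yl)docosan-3-one F2. Heating F2 with NH4OAc in aqueous AcOH should unmask 4-oxotricosanal F3, which condenses in the same flask (Paal–Knorr) to 2-nonadecyl-1H-pyrrole F4. Vilsmeier–Haack formylation (POCl3, DMF, 0 °C; then aq. NaOAc) at the free α-position would then give 19.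

2. Step 5 (Petasis coupling). Transfer of the unsubstituted vinyl group from the pinacol boronate may be too slow, so that imino acid 11 reverts or decomposes before the C–C bond forms. The fallback brings in the two-carbon unit as a more nucleophilic styryl group and lets metathesis expel styrene; it sets out from amine 8 and comes back at pyrroline 16. Amine 8, glyoxylic acid monohydrate 9 and (E)-2-phenylvinylboronic acid would be combined under the same conditions to give (E)-2-(docos-1-en-3-ylamino)-4-phenylbut-3-enoic acid F5. Esterification with TMSCHN2 should give methyl (E)-2-(docos-1-en-3-ylamino)-4-phenylbut-3-enoate F6. Treatment with TsOH·H2O would form (docos-1-en-3-yl)[(E)-1-methoxy-1-oxo-4-phenylbut-3-en-2-yl]ammonium 4-methylbenzenesulfonate F7 in the flask. Under the catalyst and conditions of step 7 the ruthenium alkylidene should load on the terminal vinyl group and close onto the styryl alkene, giving 15 and, after NaHCO3, 16.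

3. Step 9 (Weinreb aminolysis). The N-metalated pyrrole donates electron density into the ester carbonyl, so the aminolysis may stall, and forcing it risks degrading the pyrrole. The fallback activates the acyl group as the acid instead of activating the amine; it sets out from ester 17 and comes back at Weinreb amide 18. Saponification (NaOH, EtOH/H2O, reflux; cold acidification to about pH 4 to avoid decarboxylation) should give 5-nonadecyl-1H-pyrrole-2-carboxylic acid F8. Carbodiimide coupling (EDC·HCl, HOBt, MeNH(OMe)·HCl, iPr2NEt, CH2Cl2/DMF, rt) would then give 18.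

**Further compounds**

F1 | step 7 | 1-(1,3-dioxolan-2-yl)docosan-3-ol (racemic) | CCCCCCCCCCCCCCCCCCCC(O)CCC1OCCO1
F2 | step 7 | 1-(1,3-dioxolan-2-yl)docosan-3-one | CCCCCCCCCCCCCCCCCCCC(=O)CCC1OCCO1
F3 | step 7 | 4-oxotricosanal (not isolated) | CCCCCCCCCCCCCCCCCCCC(=O)CCC=O
F4 | step 7 | 2-nonadecyl-1H-pyrrole | CCCCCCCCCCCCCCCCCCCc1ccc[nH]1
F5 | step 5 | (E)-2-(docos-1-en-3-ylamino)-4-phenylbut-3-enoic acid (racemic, both diastereomers) | C=CC(NC(/C=C/c1ccccc1)C(=O)O)CCCCCCCCCCCCCCCCCCC
F6 | step 5 | methyl (E)-2-(docos-1-en-3-ylamino)-4-phenylbut-3-enoate (racemic, both diastereomers) | C=CC(NC(/C=C/c1ccccc1)C(=O)OC)CCCCCCCCCCCCCCCCCCC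
F7 | step 5 | (docos-1-en-3-yl)[(E)-1-methoxy-1-oxo-4-phenylbut-3-en-2-yl]ammonium 4-methylbenzenesulfonate (not isolated) | C=CC([NH2+]C(/C=C/c1ccccc1)C(=O)OC)CCCCCCCCCCCCCCCCCCC.Cc1ccc(S(=O)(=O)[O-])cc1
F8 | step 9 | 5-nonadecyl-1H-pyrrole-2-carboxylic acid | CCCCCCCCCCCCCCCCCCCc1ccc(C(=O)O)[nH]1
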